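The synthesis rests on disconnecting the dihydropyran ring between the benzylic methylene C4 and the aromatic carbon C4a. Ring A is carried as a 4-bromo-3,5-dimethoxyphenyl ether: its two free ortho carbons are equivalent and each is flanked by the ether oxygen O1 and a methoxy group and lies para to the other methoxy group, while bromine marks C6 for the later acyl group. The precursor is an open-chain primary alcohol in which O1–C2 is already a tertiary ether and C3, set by copper hydride hydroboration, carries the prenyl group. Triflation then lets the arene displace the leaving group, closing the chromane in one operation without disturbing C3 or the prenyl alkene.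

Key step: step 5

Assumption: the face selectivity of the copper hydride insertion in step 4 is taken to follow the usual quadrant model with the tertiary ether carbon as the large substituent, and the DTBM-SEGPHOS enantiomer is chosen to deliver the configuration drawn. Compound 1 is taken as a catalogue chemical.

Step 1
Reactants: 1 4-bromo-3,5-dimethoxyphenol; 2 3-bromo-3-methylbutan-2-one
Product: 3 3-(4-bromo-3,5-dimethoxyphenoxy)-3-methylbutan-2-one
Conditions: K2CO3, KI (cat.), acetone, 55 °C
Reagents that add atoms: none
Why: Williamson-type O-alkylation: the phenoxide should displace bromide from the tertiary carbon because the adjacent carbonyl group activates it toward substitution, which installs the O1–C2 tertiary ether with both methyl groups in place.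

Step 2
Reactants: 3 3-(4-bromo-3,5-dimethoxyphenoxy)-3-methylbutan-2-one
Product: 4 3-(4-bromo-3,5-dimethoxyphenoxy)-3-methylbut-1-en-2-yl trifluoromethanesulfonate
Conditions: KN(SiMe3)2, THF, −78 °C; then PhNTf2, −78 to 0 °C
Reagents that add atoms: N-phenylbis(trifluoromethanesulfonimide), O=S(=O)(N(c1ccccc1)S(=O)(=O)C(F)(F)F)C(F)(F)F
Why: Enol triflate formation: the methyl group is the only enolisable position, so kinetic deprotonation and O-sulfonylation of the potassium enolate should give the terminal vinyl triflate alone.

Step 3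
Reactants: 4 3-(4-bromo-3,5-dimethoxyphenoxy)-3-methylbut-1-en-2-yl trifluoromethanesulfonate; 5 tributyl(3-methylbut-2-en-1-yl)stannane
Product: 6 2-bromo-5-[(2,6-dimethyl-3-methylidenehept-5-en-2-yl)oxy]-1,3-dimethoxybenzene
Conditions: Pd2(dba)3 (cat.), AsPh3, LiCl, NMP, rt
Reagents that add atoms: none
Why: Stille coupling: oxidative addition to zerovalent palladium should occur at the vinyl triflate rather than at the aryl bromide flanked by two methoxy groups, the prenyl group is delivered at its less substituted terminus, and room temperature keeps the allylic aryl ether product from ionising or undergoing Claisen rearrangement.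

Step 4
Reactants: 6 2-bromo-5-[(2,6-dimethyl-3-methylidenehept-5-en-2-yl)oxy]-1,3-dimethoxybenzene
Product: 8 (2S)-2-[2-(4-bromo-3,5-dimethoxyphenoxy)propan-2-yl]-5-methylhex-4-en-1-ol, via alkyl pinacol boronate 7 (not isolated)
Conditions: CuCl (cat.), DTBM-SEGPHOS of the enantiomeric series that gives (2S)-8, NaOt-Bu (cat.), HBpin, toluene, rt; then NaOH, H2O2, THF/H2O, 0 °C
Reagents that add atoms: hydrogen peroxide, OO
Why: Copper hydride-catalysed enantioselective anti-Markovnikov hydroboration of an unactivated 1,1-disubstituted alkene followed by stereoretentive oxidation: the ligand-bound Cu–H should add to the alkene face defined by the large tertiary ether carbon against the small CH2 of the prenyl arm, which sets C3, while the trisubstituted prenyl alkene and the aryl bromide do not react.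

Step 5
Reactants: 8 (2S)-2-[2-(4-bromo-3,5-dimethoxyphenoxy)propan-2-yl]-5-methylhex-4-en-1-ol
Product: 10 (3S)-6-bromo-5,7-dimethoxy-2,2-dimethyl-3-(3-methylbut-2-en-1-yl)-3,4-dihydro-2H-1-benzopyran, via primary triflate 9 (not isolated)
Conditions: Tf2O, 2,6-di-tert-butyl-4-methylpyridine, CH2Cl2, −78 to 0 °C
Reagents that add atoms: none
Why: O-triflation gives primary triflate 9, and the aromatic carbon ortho to the ether oxygen (the future C4a), which is also ortho to one methoxy group and para to the other, should attack the CH2–OTf carbon from the rear in an aryl-assisted displacement, after which the arenium ion loses its proton to the hindered pyridine. The closest known reaction type is the intramolecular Friedel–Crafts cyclialkylation of primary sulfonates onto alkoxy-activated arenes (aryl participation in solvolysis). The dihydropyran ring closes in a 6-exo-tet mode, the tether O1–C2–C3 holding C4 over the ortho carbon. No stereocentre is formed, and C3, set in step 4, is a spectator because the displacement is concerted at C4 and no cation or enol can develop next to it. Regioselectivity is secured by the substrate: the two free ortho carbons are equivalent and the para carbon carries bromine, so only one chromane can form. Chemoselectivity over the prenyl alkene follows from ring size (its participation would need a cyclobutane) and from the buffering base, which keeps triflic acid away from the alkene and the tertiary ether.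

Step 6
Reactants: 10 (3S)-6-bromo-5,7-dimethoxy-2,2-dimethyl-3-(3-methylbut-2-en-1-yl)-3,4-dihydro-2H-1-benzopyran; 11 N-methoxy-N-methylacetamide
Product: 12 1-[(3S)-5,7-dimethoxy-2,2-dimethyl-3-(3-methylbut-2-en-1-yl)-3,4-dihydro-2H-1-benzopyran-6-yl]ethan-1-one
Conditions: t-BuLi (2 equiv), THF, −78 °C; then 11, −78 to 0 °C; then H2O
Reagents that add atoms: none
Why: Bromine–lithium exchange followed by Weinreb ketone synthesis: the aryllithium forms exactly at C6 between the two methoxy groups and its adduct with the amide is a stable chelate that releases the methyl ketone only on work-up.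

Step 7
Reactants: 12 1-[(3S)-5,7-dimethoxy-2,2-dimethyl-3-(3-methylbut-2-en-1-yl)-3,4-dihydro-2H-1-benzopyran-6-yl]ethan-1-one
Product: 13 1-[(3S)-5-hydroxy-7-methoxy-2,2-dimethyl-3-(3-methylbut-2-en-1-yl)-3,4-dihydro-2H-1-benzopyran-6-yl]ethan-1-one
Conditions: BCl3 (1.1 equiv), CH2Cl2, −78 to −40 °C; then H2O
Reagents that add atoms: none
Why: Chelation-directed ether cleavage by BCl3 ortho to the ketone: of the two ortho methoxy groups, the one at C5 is flanked by the acetyl group and C4a, is twisted out of the ring plane and is therefore the more basic and the more exposed to chloride, so it should be cleaved selectively at a temperature that spares the prenyl alkene and the tertiary ring ether.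

Step 8
Reactants: 14 2,4-dihydroxybenzaldehyde
Product: 15 2,4-bis(methoxymethoxy)benzaldehyde
Conditions: NaH, MOMCl, DMF, 0 °C to rt
Reagents that add atoms: chloromethyl methyl ether, COCCl
Why: Williamson etherification of both phenoxides gives the bis(methoxymethyl) ether, which keeps the aldehyde electrophilic under the basic conditions of the next step.

Step 9
Reactants: 13 1-[(3S)-5-hydroxy-7-methoxy-2,2-dimethyl-3-(3-methylbut-2-en-1-yl)-3,4-dihydro-2H-1-benzopyran-6-yl]ethan-1-one; 15 2,4-bis(methoxymethoxy)benzaldehyde
Product: 16 (2E)-3-[2,4-bis(methoxymethoxy)phenyl]-1-[(3S)-5-hydroxy-7-methoxy-2,2-dimethyl-3-(3-methylbut-2-en-1-yl)-3,4-dihydro-2H-1-benzopyran-6-yl]prop-2-en-1-one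
Conditions: KOH, EtOH/H2O, rt
Reagents that add atoms: none
Why: Claisen–Schmidt condensation: the enolate of the methyl ketone adds to the non-enolisable aldehyde and the aldol eliminates water to give the conjugated E-enone, C3 being remote from every acidic position.

Step 10
Reactants: 16 (2E)-3-[2,4-bis(methoxymethoxy)phenyl]-1-[(3S)-5-hydroxy-7-methoxy-2,2-dimethyl-3-(3-methylbut-2-en-1-yl)-3,4-dihydro-2H-1-benzopyran-6-yl]prop-2-en-1-one
Product: 17 (2E)-3-(2,4-dihydroxyphenyl)-1-[(3S)-5-hydroxy-7-methoxy-2,2-dimethyl-3-(3-methylbut-2-en-1-yl)-3,4-dihydro-2H-1-benzopyran-6-yl]prop-2-en-1-one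
Conditions: HCl (3 M aq), MeOH, rt
Reagents that add atoms: none
Why: Acid-catalysed acetal exchange with methanol should remove both methoxymethyl groups under conditions mild enough to leave the prenyl alkene, the enone and the chromane ether intact, which gives the target.

Compound list
1 | 4-bromo-3,5-dimethoxyphenol | Oc1cc(OC)c(Br)c(OC)c1 | starting material
2 | 3-bromo-3-methylbutan-2-one | CC(=O)C(C)(C)Br | starting material
3 | 3-(4-bromo-3,5-dimethoxyphenoxy)-3-methylbutan-2-one | CC(=O)C(C)(C)Oc1cc(OC)c(Br)c(OC)c1 | intermediate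
4 | 3-(4-bromo-3,5-dimethoxyphenoxy)-3-methylbut-1-en-2-yl trifluoromethanesulfonate | C=C(OS(=O)(=O)C(F)(F)F)C(C)(C)Oc1cc(OC)c(Br)c(OC)c1 | intermediate
5 | tributyl(3-methylbut-2-en-1-yl)stannane | CCCC[Sn](CCCC)(CCCC)CC=C(C)C | starting material
6 | 2-bromo-5-[(2,6-dimethyl-3-methylidenehept-5-en-2-yl)oxy]-1,3-dimethoxybenzene | C=C(CC=C(C)C)C(C)(C)Oc1cc(OC)c(Br)c(OC)c1 | intermediate
7 | 2-[(2R)-2-[2-(4-bromo-3,5-dimethoxyphenoxy)propan-2-yl]-5-methylhex-4-en-1-yl]-4,4,5,5-tetramethyl-1,3,2-dioxaborolane | CC1(C)OB(C[C@H](CC=C(C)C)C(C)(C)Oc2cc(OC)c(Br)c(OC)c2)OC1(C)C | intermediate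
8 | (2S)-2-[2-(4-bromo-3,5-dimethoxyphenoxy)propan-2-yl]-5-methylhex-4-en-1-ol | OC[C@H](CC=C(C)C)C(C)(C)Oc1cc(OC)c(Br)c(OC)c1 | intermediate
9 | (2S)-2-[2-(4-bromo-3,5-dimethoxyphenoxy)propan-2-yl]-5-methylhex-4-en-1-yl trifluoromethanesulfonate | O=S(=O)(OC[C@H](CC=C(C)C)C(C)(C)Oc1cc(OC)c(Br)c(OC)c1)C(F)(F)F | intermediate
10 | (3S)-6-bromo-5,7-dimethoxy-2,2-dimethyl-3-(3-methylbut-2-en-1-yl)-3,4-dihydro-2H-1-benzopyran | COc1cc2c(c(OC)c1Br)C[C@H](CC=C(C)C)C(C)(C)O2 | intermediate
11 | N-methoxy-N-methylacetamide | CC(=O)N(C)OC | starting material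
12 | 1-[(3S)-5,7-dimethoxy-2,2-dimethyl-3-(3-methylbut-2-en-1-yl)-3,4-dihydro-2H-1-benzopyran-6-yl]ethan-1-one | COc1cc2c(c(OC)c1C(C)=O)C[C@H](CC=C(C)C)C(C)(C)O2 | intermediate
13 | 1-[(3S)-5-hydroxy-7-methoxy-2,2-dimethyl-3-(3-methylbut-2-en-1-yl)-3,4-dihydro-2H-1-benzopyran-6-yl]ethan-1-one | COc1cc2c(c(O)c1C(C)=O)C[C@H](CC=C(C)C)C(C)(C)O2 | intermediate
14 | 2,4-dihydroxybenzaldehyde | O=Cc1ccc(O)cc1O | starting material
15 | 2,4-bis(methoxymethoxy)benzaldehyde | COCOc1ccc(C=O)c(OCOC)c1 | intermediate
16 | (2E)-3-[2,4-bis(methoxymethoxy)phenyl]-1-[(3S)-5-hydroxy-7-methoxy-2,2-dimethyl-3-(3-methylbut-2-en-1-yl)-3,4-dihydro-2H-1-benzopyran-6-yl]prop-2-en-1-one | COCOc1ccc(/C=C/C(=O)c2c(OC)cc3c(c2O)C[C@H](CC=C(C)C)C(C)(C)O3)c(OCOC)c1 | intermediate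
17 | (2E)-3-(2,4-dihydroxyphenyl)-1-[(3S)-5-hydroxy-7-methoxy-2,2-dimethyl-3-(3-methylbut-2-en-1-yl)-3,4-dihydro-2H-1-benzopyran-6-yl]prop-2-en-1-one | COc1cc2c(c(O)c1C(=O)/C=C/c1ccc(O)cc1O)C[C@H](CC=C(C)C)C(C)(C)O2 | target

Total step count: 10. Longest linear sequence: 9 steps (steps 1 to 7, then 9 and 10); step 8 prepares the aldehyde partner.

Steps most likely to fail

Step 5 (key ring closure). The aryl-assisted displacement may be too slow at the hindered, branched carbon, so that the primary triflate is lost to elimination or to capture by adventitious nucleophiles before the ring closes. Fallback: the aryl–CH2 bond is made by cross-coupling instead. It sets out from boronate 7, which is isolated rather than oxidised. N-Iodosuccinimide (MeCN, 0 °C) should iodinate one of the two equivalent ring positions ortho to the ether oxygen, the only unsubstituted ones, to give 2-[(2R)-2-[2-(4-bromo-2-iodo-3,5-dimethoxyphenoxy)propan-2-yl]-5-methylhex-4-en-1-yl]-4,4,5,5-tetramethyl-1,3,2-dioxaborolane F1. Pd(OAc)2 and RuPhos with aqueous K3PO4 in dioxane at 80 °C should then effect an intramolecular B-alkyl Suzuki–Miyaura coupling at the carbon–iodine bond, which undergoes oxidative addition far faster than the doubly flanked carbon–bromine bond, and the route is rejoined at chromane 10.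

Step 4 (stereocentre). Poor facial selectivity, or sluggish insertion of copper hydride into the alkene beside the quaternary carbon, would erode the only stereocentre. Fallback: resolution instead of asymmetric catalysis. It sets out from diene 6. 9-Borabicyclo[3.3.1]nonane (THF, rt) should hydroborate the 1,1-disubstituted alkene alone to give 9-[2-[2-(4-bromo-3,5-dimethoxyphenoxy)propan-2-yl]-5-methylhex-4-en-1-yl]-9-borabicyclo[3.3.1]nonane F2, which is oxidised (NaOH, H2O2) to rac-2-[2-(4-bromo-3,5-dimethoxyphenoxy)propan-2-yl]-5-methylhex-4-en-1-ol F3. Lipase from Burkholderia cepacia with vinyl acetate (t-BuOMe, rt) is expected to acylate one enantiomer, assumed here to be the (R)-alcohol, which is removed as (2R)-2-[2-(4-bromo-3,5-dimethoxyphenoxy)propan-2-yl]-5-methylhex-4-en-1-yl acetate F4. The unreacted (S)-alcohol is compound 8, where the route is rejoined.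

Step 7 (selective demethylation). Loss of site selectivity between the two methoxy groups ortho to the ketone, or attack of the Lewis acid and of liberated HCl on the prenyl alkene, would give isomeric or chlorinated phenols. Fallback: the selectivity is moved to an alkylation. It sets out from ketone 12. Excess NaSEt (DMF, 130 °C) should cleave both methyl ethers under non-acidic conditions to give 1-[(3S)-5,7-dihydroxy-2,2-dimethyl-3-(3-methylbut-2-en-1-yl)-3,4-dihydro-2H-1-benzopyran-6-yl]ethan-1-one F5. One equivalent of MeI with K2CO3 in acetone should then methylate the less hindered 7-hydroxyl, the 5-hydroxyl being flanked by C4a and held in the stronger hydrogen bond to the ketone, and the route is rejoined at phenol 13.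

Further compounds
F1 | step 5 | 2-[(2R)-2-[2-(4-bromo-2-iodo-3,5-dimethoxyphenoxy)propan-2-yl]-5-methylhex-4-en-1-yl]-4,4,5,5-tetramethyl-1,3,2-dioxaborolane | CC1(C)OB(C[C@H](CC=C(C)C)C(C)(C)Oc2cc(OC)c(Br)c(OC)c2I)OC1(C)C
F2 | step 4 | 9-[2-[2-(4-bromo-3,5-dimethoxyphenoxy)propan-2-yl]-5-methylhex-4-en-1-yl]-9-borabicyclo[3.3.1]nonane | CC(C)=CCC(CB1C2CCCC1CCC2)C(C)(C)Oc1cc(OC)c(Br)c(OC)c1
F3 | step 4 | rac-2-[2-(4-bromo-3,5-dimethoxyphenoxy)propan-2-yl]-5-methylhex-4-en-1-ol | OCC(CC=C(C)C)C(C)(C)Oc1cc(OC)c(Br)c(OC)c1
F4 | step 4 | (2R)-2-[2-(4-bromo-3,5-dimethoxyphenoxy)propan-2-yl]-5-methylhex-4-en-1-yl acetate | CC(=O)OC[C@@H](CC=C(C)C)C(C)(C)Oc1cc(OC)c(Br)c(OC)c1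
F5 | step 7 | 1-[(3S)-5,7-dihydroxy-2,2-dimethyl-3-(3-methylbut-2-en-1-yl)-3,4-dihydro-2H-1-benzopyran-6-yl]ethan-1-one | CC(=O)c1c(O)cc2c(c1O)C[C@H](CC=C(C)C)C(C)(C)O2
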